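**The decision.** We charge the partner at the start, and if one reagent has to be dosed, it is the starting material.

| flask | starting material | partner | remark | time |
|---|---|---|---|---|
| teal | 0.29 M | 1 equiv | run made earlier |  |
| blue | 0.19 M | 1 equiv | run made earlier |  |
| grey | 0.43 M | 1 equiv | run made earlier |  |
| red | 0.29 M | 1.5 equiv | run made earlier |  |
| epsilon | 0.29 M | 1.00 equiv | everything together at the start | 1.0 h |
| theta | 0.29 M | 1.00 equiv (fed, over 40 min) | all else is in the flask from the start; the feed brings no volume worth counting | 1.0 h |
| gamma | 0.29 M (fed, over 40 min) | 1.00 equiv | all else is in the flask from the start; the feed brings no volume worth counting | 1.0 h |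

| run | time / min | target / % |
|---|---|---|
| teal | 3.00 | 3.3 |
| teal | 5.00 | 4.6 |
| teal | 10.0 | 16.9 |
| teal | 20.0 | 37.0 |
| teal | 40.0 | 64.8 |
| blue | 10.0 | 12.9 |
| blue | 20.0 | 30.5 |
| blue | 30.0 | 47.0 |
| blue | 40.0 | 56.1 |
| blue | 50.0 | 65.3 |
| grey | 10.0 | 23.1 |
| grey | 20.0 | 44.5 |
| grey | 30.0 | 59.8 |
| grey | 40.0 | 69.8 |
| grey | 50.0 | 76.0 |
| red | 4.00 | 6.0 |
| red | 8.00 | 18.2 |
| red | 15.0 | 38.9 |
| red | 25.0 | 63.2 |
| red | 50.0 | 90.1 |

(scatter of a reading: 1 percentage point)

- the numbers in the tables scatter with a standard deviation of 1 percentage point

1. the flask with the highest amount of target, in percent of the starting material charged ("all alike" if they lie within 1.5 percentage points) (epsilon / theta / gamma / all alike)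
2. final target, as a percentage of the starting material charged, in epsilon
3. final target, as a percentage of the starting material charged, in theta
4. final target, as a percentage of the starting material charged, in gamma

**Opening entry.** We book against teal, since epsilon is teal read later. In teal, target over the part of the charge that is not yet target climbs from 0.587 at 20.0 min to 1.84 at 40.0 min, which is 0.0627 /min, the second-order plot after its slow start. Carried on to 1.0 h, our books for epsilon show 75.6 % of the charge as target. Red, with 1.5 equiv of partner, reached in 25.0 min about what teal reached in 40.0 min, so we let the pace follow the partner.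

**Lateness entry.** In theta the partner is the limiting reagent while it is fed. We book a lateness of 20.0 min, the mean delay of a fed charge behind one charged at the start; for a steady feed that is half of the feed time. We assume theta runs on teal's clock set back by that much. At 1.0 h it then reads teal at 40.0 min: 64.8 % target, 35.2 % of the charge not yet target. Gamma has its partner in from the start, so we place it just under epsilon.

**The forecast.** It names epsilon, with 77 %, theta 70 % (63 % to 76 %) and gamma 73 %, and holds that “Mild saturation in starting material favours feeding it (gamma) slightly over feeding partner (theta)”. Our theta stands 5.2 points lower.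

**The flasks.** Highest is epsilon: epsilon 76.4 %, theta 62.0 %, gamma 72.7 %.

    open intermediate + second intermediate → target (k = 0.00644 /M/s)
    starting material ⇌ open intermediate (K = 31.2, k = 0.0265 /s)
    partner → second intermediate (k = 9.41 × 10⁻⁴ /s)
    starting material + target → side product (k = 0.00244 /M/s)

**Theta's close.** Theta's books at 1.00 h close with 62.0 % target, 34.7 % open intermediate, 2.26 % side product, counted as two, and 1.11 % starting material. The clock set back by 20.0 min stood 2.8 points above that target. Dosed over 4.00 min, theta has a lateness of 2.00 min, and teal's line, carried on to 58.0 min, gives 74.8 %; that flask gave 75.5 %.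

The earlier runs and the new flask stem from a simulated flask from invented constants; noise was put on by code.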